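**Retrosynthetic overview**

1. The butenolide comes last: the C12–C13 bond by B-alkyl Suzuki coupling of the 9-BBN adduct of a C9-vinyl diene with 4-bromofuran-2(5H)-one. The vinyl group comes from the C11 ester (reduction, oxidation, Wittig).
2. The 2α- and 6α-hydroxyls come from a 2,6-diketone by hydride delivery on the β-face from the axial 19-CH2OH.
3. Ring B comes from a [3+3] Michael–Dieckmann annulation of dimethyl 3-methylglutaconate (C7, C8, C9, C11, C17) with the ring A enone–lactone 8. The enabling feature: C10 is the β-carbon of the C2 carbonyl (C2–C1=C10), and C6 is an acyl carbon on the neighbouring C5, held to O19 of C4 as a cis-fused γ-lactone. Ring A thus offers two electrophilic carbons (C10, C6) three atoms apart to the two nucleophilic carbons (C9, C7) of the glutaconate.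
4. Ring order: ring A first (enantioselective Diels–Alder, sets C4), then the temporary lactone ring, then ring B (which opens the lactone and frees 19-OH); the butenolide ring is brought in intact.

Key step: step 7

Assumption: the (S)-oxazaborolidinium catalyst of step 3 is taken to expose the enal face that its accepted model for 2-substituted acroleins predicts; if the opposite sense were found, its enantiomer would be used.

**Step 1**
Reactants: 1 (E)-3-methylpent-2-en-4-yn-1-ol
Product: 2 (E)-3-methylpent-2-en-4-yn-1-yl acetate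
Conditions: Ac2O, Et3N, DMAP (cat.), CH2Cl2, 0 °C → rt
Reagents that add atoms: acetic anhydride CC(=O)OC(C)=O
Why: DMAP-catalysed acyl transfer masks the primary alcohol so that it does not bind the boron Lewis acid of step 3; no stereocenter is formed.

**Step 2**
Reactants: 2 (E)-3-methylpent-2-en-4-yn-1-yl acetate
Product: 3 (E)-3-methylpenta-2,4-dien-1-yl acetate
Conditions: H2 (1 atm), Pd/CaCO3 poisoned with Pb(OAc)2, quinoline, EtOAc, 0 °C, stopped after 1 equiv H2
Reagents that add atoms: none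
Why: Partial hydrogenation of the terminal alkyne on the poisoned palladium surface should stop at the alkene and leave the (E)-trisubstituted double bond untouched; no stereocenter is formed.

**Step 3**
Reactants: 3 (E)-3-methylpenta-2,4-dien-1-yl acetate; 4 methacrolein
Product: 5 [(1R,6S)-6-formyl-2,6-dimethylcyclohex-2-en-1-yl]methyl acetate
Conditions: (S)-3,3-diphenyl-1-(o-tolyl)tetrahydropyrrolo[1,2-c][1,3,2]oxazaborole activated with HNTf2 (20 mol %), CH2Cl2, −78 → −40 °C
Reagents that add atoms: none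
Why: Lewis acid-catalysed Diels–Alder reaction in which the unsubstituted diene terminus (C2) bonds to the β-carbon of the bound enal and the substituted terminus (C5) to its α-carbon ("ortho" orientation, directed by the terminal CH2OAc group); the chiral oxazaborolidinium shields one enal face so that quaternary C4 should form as (S), and formyl-endo approach to the (E)-diene places CHO and CH2OAc cis.

**Step 4**
Reactants: 5 [(1R,6S)-6-formyl-2,6-dimethylcyclohex-2-en-1-yl]methyl acetate
Product: 6 [(1S,2R)-1,3-dimethylcyclohex-3-ene-1,2-diyl]dimethanol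
Conditions: NaBH4, MeOH, 0 °C; then K2CO3 (cat.), MeOH, rt
Reagents that add atoms: none
Why: Hydride reduction of the aldehyde followed by base-catalysed transesterification of the acetate should give the 1,4-diol without touching either stereocenter.

**Step 5**
Reactants: 6 [(1S,2R)-1,3-dimethylcyclohex-3-ene-1,2-diyl]dimethanol
Product: 7 (3aS,7aR)-3a,7-dimethyl-3a,4,5,7a-tetrahydro-2-benzofuran-1(3H)-one
Conditions: TEMPO (cat.), PhI(OAc)2, CH2Cl2, rt
Reagents that add atoms: none
Why: Oxoammonium oxidation should take the less hindered C6 alcohol (the C19 alcohol is neopentylic) to the aldehyde, which the C19 hydroxyl traps as the lactol and which is oxidised on to the cis-fused γ-lactone (oxidative lactonisation); the stereocenters are retained.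

**Step 6**
Reactants: 7 (3aS,7aR)-3a,7-dimethyl-3a,4,5,7a-tetrahydro-2-benzofuran-1(3H)-one
Product: 8 (3aS,7aR)-3a,7-dimethyl-3a,4-dihydro-2-benzofuran-1,5(3H,7aH)-dione
Conditions: Rh2(cap)4 (cap = caprolactamate, 1 mol %), t-BuOOH, K2CO3 (cat.), CH2Cl2, rt
Reagents that add atoms: tert-butyl hydroperoxide CC(C)(C)OO
Why: Radical allylic oxidation (tert-butylperoxy radical, mixed peroxide, enone) should attack the only allylic CH2 (C2), the allylic C5–H being deactivated by the lactone carbonyl; C5 becomes acidic in 8 and would settle as the more stable cis-fused lactone had any trans isomer been carried along.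

**Step 7**
Reactants: 8 (3aS,7aR)-3a,7-dimethyl-3a,4-dihydro-2-benzofuran-1,5(3H,7aH)-dione; 9 dimethyl 3-methylpent-2-enedioate (dimethyl 3-methylglutaconate)
Product: 11 dimethyl (4aR,5S,8aS)-5-(hydroxymethyl)-2,5,8a-trimethyl-4,7-dioxo-3,4,4a,5,6,7,8,8a-octahydronaphthalene-1,3-dicarboxylate, via Michael adduct 10 (not isolated)
Conditions: 9 (1.5 equiv), KOt-Bu (2.5 equiv), THF/t-BuOH, 0 → 65 °C; then aq. HCl, 0 °C
Reagents that add atoms: none
Why: Michael–Dieckmann [3+3] annulation: the potassium anion of 9 (a vinylogous malonate) adds through C9 to the enone β-carbon C10, proton transfer regenerates the stabilised anion, and this attacks the γ-lactone carbonyl C6 through C7 and expels the C19 alkoxide, the reversible addition being pulled forward because 11 leaves the equilibria as its β-keto ester enolate. The closest known reaction type is the Michael–Claisen route from malonate and a β,β-disubstituted enone to a cyclohexane-1,3-dione (dimedone synthesis), here with a lactone as the acyl acceptor. Ring B closes by 6-exo-trig attack of the ester enolate carbon on the lactone carbonyl (enolexo mode); closure through C9 would need a four-membered ring. The quaternary C10 is set by approach to the convex α-face of the cis-fused bicycle, anti to the pseudoaxial C5–C6 bond, so that C9 and C6 are trans and the new decalin is trans-fused (10β-methyl, 5α-H); C5, now α to the C6 ketone, can equilibrate and should remain 5α. The step needs conjugate addition before acylation, which the poor intermolecular acylating power of a lactone towards a stabilised carbanion should secure, and it places the C8=C9 double bond and the C17 methyl without ambiguity because both are already in 9 and its anion is symmetrical about C8.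

**Step 8**
Reactants: 11 dimethyl (4aR,5S,8aS)-5-(hydroxymethyl)-2,5,8a-trimethyl-4,7-dioxo-3,4,4a,5,6,7,8,8a-octahydronaphthalene-1,3-dicarboxylate
Product: 12 methyl (1S,4aR,5S,8aS)-5-(hydroxymethyl)-2,5,8a-trimethyl-4,7-dioxo-1,4,4a,5,6,7,8,8a-octahydronaphthalene-1-carboxylate
Conditions: LiCl, H2O, DMSO, 130 °C
Reagents that add atoms: none
Why: Krapcho dealkoxycarbonylation: chloride demethylates the β-keto ester at C7 and the carboxylate loses CO2, while the C11 ester, which is not β to a ketone, should survive at this temperature; the hot medium should leave the conjugated 7-en-6-one with the C9 ester equatorial (thermodynamic protonation), a center that is removed again in step 9.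

**Step 9**
Reactants: 12 methyl (1S,4aR,5S,8aS)-5-(hydroxymethyl)-2,5,8a-trimethyl-4,7-dioxo-1,4,4a,5,6,7,8,8a-octahydronaphthalene-1-carboxylate
Product: 14 methyl (4S,4aR,5S,7R,8aS)-4,7-dihydroxy-5-(hydroxymethyl)-2,5,8a-trimethyl-3,4,4a,5,6,7,8,8a-octahydronaphthalene-1-carboxylate, via β,γ-unsaturated ketone 13 (not isolated)
Conditions: KOt-Bu (4 equiv), THF/t-BuOH, 0 °C; added to AcOH/MeCN, −40 °C; then Me4N[BH(OAc)3], −40 → −10 °C
Reagents that add atoms: none
Why: Deprotonation at C9 gives the extended enolate (whichever tautomer step 8 delivers), whose kinetic protonation at C7 moves the double bond to C8=C9 (deconjugation of an enone through its dienolate); the axial 19-hydroxyl then exchanges onto the triacetoxyborohydride and delivers hydride to the β-faces of the C6 and C2 carbonyls (hydroxyl-directed reduction), which should set both new carbinol centers as the equatorial 6α- and 2α-alcohols.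

**Step 10**
Reactants: 14 methyl (4S,4aR,5S,7R,8aS)-4,7-dihydroxy-5-(hydroxymethyl)-2,5,8a-trimethyl-3,4,4a,5,6,7,8,8a-octahydronaphthalene-1-carboxylate
Product: 15 methyl (4S,4aR,5S,7R,8aS)-4,7-bis[(tert-butyldimethylsilyl)oxy]-5-{[(tert-butyldimethylsilyl)oxy]methyl}-2,5,8a-trimethyl-3,4,4a,5,6,7,8,8a-octahydronaphthalene-1-carboxylate
Conditions: t-BuMe2SiOTf, 2,6-lutidine, CH2Cl2, −78 → 0 °C
Reagents that add atoms: tert-butyldimethylsilyl trifluoromethanesulfonate CC(C)(C)[Si](C)(C)OS(=O)(=O)C(F)(F)F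
Why: The silyl triflate should silylate all three hydroxyls, including the hindered 6α- and neopentylic 19-positions, so that the side chain can be built without free alcohols; no stereocenter is changed.

**Step 11**
Reactants: 15 the tris-silyl ester above
Product: 16 [(4S,4aR,5S,7R,8aS)-4,7-bis[(tert-butyldimethylsilyl)oxy]-5-{[(tert-butyldimethylsilyl)oxy]methyl}-2,5,8a-trimethyl-3,4,4a,5,6,7,8,8a-octahydronaphthalen-1-yl]methanol
Conditions: i-Bu2AlH, CH2Cl2, −78 → −20 °C; aq. sodium potassium tartrate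
Reagents that add atoms: none
Why: Aluminium hydride reduction of the conjugated ester should give the C11 allylic alcohol, silyl ethers and the tetrasubstituted alkene being inert.

**Step 12**
Reactants: 16 the C11 allylic alcohol above
Product: 17 (4S,4aR,5S,7R,8aS)-4,7-bis[(tert-butyldimethylsilyl)oxy]-5-{[(tert-butyldimethylsilyl)oxy]methyl}-2,5,8a-trimethyl-3,4,4a,5,6,7,8,8a-octahydronaphthalene-1-carbaldehyde
Conditions: MnO2 (excess), CH2Cl2, rt
Reagents that add atoms: none
Why: MnO2 oxidises only the allylic alcohol and gives the conjugated enal without moving the C8=C9 double bond.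

**Step 13**
Reactants: 17 the enal above
Product: 18 (4S,4aR,5S,7R,8aS)-1-ethenyl-4,7-bis[(tert-butyldimethylsilyl)oxy]-5-{[(tert-butyldimethylsilyl)oxy]methyl}-2,5,8a-trimethyl-3,4,4a,5,6,7,8,8a-octahydronaphthalene
Conditions: Ph3PCH3Br, KN(SiMe3)2, THF, −78 → 0 °C
Reagents that add atoms: methyltriphenylphosphonium bromide C[P+](c1ccccc1)(c1ccccc1)c1ccccc1.[Br-]
Why: Wittig methylenation of the hindered enal should be faster than γ-deprotonation at low temperature and gives the C9 vinyl group (C11=C12).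

**Step 14**
Reactants: 18 the vinyl diene above; 19 4-bromofuran-2(5H)-one
Product: 21 4-{2-[(4S,4aR,5S,7R,8aS)-4,7-bis[(tert-butyldimethylsilyl)oxy]-5-{[(tert-butyldimethylsilyl)oxy]methyl}-2,5,8a-trimethyl-3,4,4a,5,6,7,8,8a-octahydronaphthalen-1-yl]ethyl}furan-2(5H)-one, via alkyl-9-BBN borane 20 (not isolated)
Conditions: 9-BBN, THF, rt; then 19, PdCl2(dppf) (5 mol %), Ph3As, Cs2CO3, DMF/H2O, rt → 40 °C
Reagents that add atoms: none
Why: Anti-Markovnikov hydroboration of the monosubstituted vinyl group (the tetrasubstituted C8=C9 bond is inert to 9-BBN) puts boron on C12, and B-alkyl Suzuki–Miyaura coupling with the vinylogous acyl bromide should join C12 to C13 of the intact butenolide.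

**Step 15**
Reactants: 21 the tris-silyl butenolide above
Product: 22 4-{2-[(4S,4aR,5S,7R,8aS)-4,7-dihydroxy-5-(hydroxymethyl)-2,5,8a-trimethyl-3,4,4a,5,6,7,8,8a-octahydronaphthalen-1-yl]ethyl}furan-2(5H)-one (target)
Conditions: HF·pyridine, THF/pyridine, 0 °C → rt
Reagents that add atoms: none
Why: Fluoride-mediated cleavage of the three silyl ethers under buffered acidic conditions should leave the butenolide and the homoallylic 6α-alcohol intact and give the target.

**Compound list**

1 | (E)-3-methylpent-2-en-4-yn-1-ol | C#C/C(C)=C/CO | starting material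
2 | (E)-3-methylpent-2-en-4-yn-1-yl acetate | C#C/C(C)=C/COC(C)=O | intermediate
3 | (E)-3-methylpenta-2,4-dien-1-yl acetate | C=C/C(C)=C/COC(C)=O | intermediate
4 | methacrolein (2-methylprop-2-enal) | C=C(C)C=O | starting material
5 | [(1R,6S)-6-formyl-2,6-dimethylcyclohex-2-en-1-yl]methyl acetate (CHO and CH2OAc cis) | CC1=CCC[C@](C)(C=O)[C@@H]1COC(C)=O | intermediate
6 | [(1S,2R)-1,3-dimethylcyclohex-3-ene-1,2-diyl]dimethanol | CC1=CCC[C@](C)(CO)[C@@H]1CO | intermediate
7 | (3aS,7aR)-3a,7-dimethyl-3a,4,5,7a-tetrahydro-2-benzofuran-1(3H)-one (cis-fused) | CC1=CCC[C@]2(C)COC(=O)[C@H]12 | intermediate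
8 | (3aS,7aR)-3a,7-dimethyl-3a,4-dihydro-2-benzofuran-1,5(3H,7aH)-dione (ring A enone–lactone) | CC1=CC(=O)C[C@]2(C)COC(=O)[C@H]12 | intermediate
9 | dimethyl 3-methylpent-2-enedioate (dimethyl 3-methylglutaconate, E/Z mixture) | COC(=O)C=C(C)CC(=O)OC | starting material
10 | dimethyl 4-[(3aS,7aR)-3a,7-dimethyl-1,5-dioxooctahydro-2-benzofuran-7-yl]-3-methylpent-2-enedioate (new bond at C10 anti to the lactone; C9 epimers) | COC(=O)C=C(C)C(C(=O)OC)[C@@]1(C)CC(=O)C[C@]2(C)COC(=O)[C@H]12 | intermediate (not isolated)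
11 | dimethyl (4aR,5S,8aS)-5-(hydroxymethyl)-2,5,8a-trimethyl-4,7-dioxo-3,4,4a,5,6,7,8,8a-octahydronaphthalene-1,3-dicarboxylate (keto form; C3 epimers and enol interconvert) | CC1=C(C(=O)OC)[C@@]2(C)CC(=O)C[C@](C)(CO)[C@@H]2C(=O)C1C(=O)OC | intermediate
12 | methyl (1S,4aR,5S,8aS)-5-(hydroxymethyl)-2,5,8a-trimethyl-4,7-dioxo-1,4,4a,5,6,7,8,8a-octahydronaphthalene-1-carboxylate | CC1=CC(=O)[C@H]2[C@@](C)(CO)CC(=O)C[C@]2(C)[C@H]1C(=O)OC | intermediate
13 | methyl (4aR,5S,8aS)-5-(hydroxymethyl)-2,5,8a-trimethyl-4,7-dioxo-3,4,4a,5,6,7,8,8a-octahydronaphthalene-1-carboxylate | CC1=C(C(=O)OC)[C@@]2(C)CC(=O)C[C@](C)(CO)[C@@H]2C(=O)C1 | intermediate (not isolated)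
14 | methyl (4S,4aR,5S,7R,8aS)-4,7-dihydroxy-5-(hydroxymethyl)-2,5,8a-trimethyl-3,4,4a,5,6,7,8,8a-octahydronaphthalene-1-carboxylate | CC1=C(C(=O)OC)[C@@]2(C)C[C@@H](O)C[C@](C)(CO)[C@@H]2[C@@H](O)C1 | intermediate
15 | methyl (4S,4aR,5S,7R,8aS)-4,7-bis[(tert-butyldimethylsilyl)oxy]-5-{[(tert-butyldimethylsilyl)oxy]methyl}-2,5,8a-trimethyl-3,4,4a,5,6,7,8,8a-octahydronaphthalene-1-carboxylate | CC1=C(C(=O)OC)[C@@]2(C)C[C@@H](O[Si](C)(C)C(C)(C)C)C[C@](C)(CO[Si](C)(C)C(C)(C)C)[C@@H]2[C@@H](O[Si](C)(C)C(C)(C)C)C1 | intermediate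
16 | [(4S,4aR,5S,7R,8aS)-4,7-bis[(tert-butyldimethylsilyl)oxy]-5-{[(tert-butyldimethylsilyl)oxy]methyl}-2,5,8a-trimethyl-3,4,4a,5,6,7,8,8a-octahydronaphthalen-1-yl]methanol | CC1=C(CO)[C@@]2(C)C[C@@H](O[Si](C)(C)C(C)(C)C)C[C@](C)(CO[Si](C)(C)C(C)(C)C)[C@@H]2[C@@H](O[Si](C)(C)C(C)(C)C)C1 | intermediate
17 | (4S,4aR,5S,7R,8aS)-4,7-bis[(tert-butyldimethylsilyl)oxy]-5-{[(tert-butyldimethylsilyl)oxy]methyl}-2,5,8a-trimethyl-3,4,4a,5,6,7,8,8a-octahydronaphthalene-1-carbaldehyde | CC1=C(C=O)[C@@]2(C)C[C@@H](O[Si](C)(C)C(C)(C)C)C[C@](C)(CO[Si](C)(C)C(C)(C)C)[C@@H]2[C@@H](O[Si](C)(C)C(C)(C)C)C1 | intermediate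
18 | (4S,4aR,5S,7R,8aS)-1-ethenyl-4,7-bis[(tert-butyldimethylsilyl)oxy]-5-{[(tert-butyldimethylsilyl)oxy]methyl}-2,5,8a-trimethyl-3,4,4a,5,6,7,8,8a-octahydronaphthalene | CC1=C(C=C)[C@@]2(C)C[C@@H](O[Si](C)(C)C(C)(C)C)C[C@](C)(CO[Si](C)(C)C(C)(C)C)[C@@H]2[C@@H](O[Si](C)(C)C(C)(C)C)C1 | intermediate
19 | 4-bromofuran-2(5H)-one | O=C1C=C(Br)CO1 | starting material
20 | 9-{2-[(4S,4aR,5S,7R,8aS)-4,7-bis[(tert-butyldimethylsilyl)oxy]-5-{[(tert-butyldimethylsilyl)oxy]methyl}-2,5,8a-trimethyl-3,4,4a,5,6,7,8,8a-octahydronaphthalen-1-yl]ethyl}-9-borabicyclo[3.3.1]nonane | CC1=C(CCB3C4CCCC3CCC4)[C@@]2(C)C[C@@H](O[Si](C)(C)C(C)(C)C)C[C@](C)(CO[Si](C)(C)C(C)(C)C)[C@@H]2[C@@H](O[Si](C)(C)C(C)(C)C)C1 | intermediate (not isolated)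
21 | 4-{2-[(4S,4aR,5S,7R,8aS)-4,7-bis[(tert-butyldimethylsilyl)oxy]-5-{[(tert-butyldimethylsilyl)oxy]methyl}-2,5,8a-trimethyl-3,4,4a,5,6,7,8,8a-octahydronaphthalen-1-yl]ethyl}furan-2(5H)-one | CC1=C(CCC3=CC(=O)OC3)[C@@]2(C)C[C@@H](O[Si](C)(C)C(C)(C)C)C[C@](C)(CO[Si](C)(C)C(C)(C)C)[C@@H]2[C@@H](O[Si](C)(C)C(C)(C)C)C1 | intermediate
22 | 4-{2-[(4S,4aR,5S,7R,8aS)-4,7-dihydroxy-5-(hydroxymethyl)-2,5,8a-trimethyl-3,4,4a,5,6,7,8,8a-octahydronaphthalen-1-yl]ethyl}furan-2(5H)-one | CC1=C(CCC2=CC(=O)OC2)[C@@]2(C)C[C@@H](O)C[C@](C)(CO)[C@@H]2[C@@H](O)C1 | target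

**Count**

Total: 15 steps. Longest linear sequence: 15 steps (1 → 22); 4, 9 and 19 are bought.

**Three steps most likely to fail**

Step 7. The conjugate addition may stall at the hindered, doubly substituted enone carbon (the stabilised anion then being lost to self-condensation), or acylation at the lactone may come first and the ring then close with the wrong (cis) fusion.

Step 9. The deconjugated ketone may slip back into conjugation before it is reduced, or hydride may not be delivered from the 19-hydroxyl, so that the alcohols form on the wrong (axial) side. The fallback sets out from 12 and comes back at 15; it accepts the axial alcohols and inverts them.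
- Silylation of the primary alcohol (t-BuMe2SiCl, imidazole, DMF) gives methyl (1S,4aR,5S,8aS)-5-{[(tert-butyldimethylsilyl)oxy]methyl}-2,5,8a-trimethyl-4,7-dioxo-1,4,4a,5,6,7,8,8a-octahydronaphthalene-1-carboxylate F1.
- Deconjugation as in step 9 (KOt-Bu, then AcOH) followed by Li[HB(s-Bu)3] (THF, −78 °C; equatorial attack) gives methyl (4R,4aR,5S,7S,8aS)-5-{[(tert-butyldimethylsilyl)oxy]methyl}-4,7-dihydroxy-2,5,8a-trimethyl-3,4,4a,5,6,7,8,8a-octahydronaphthalene-1-carboxylate F2.
- Double Mitsunobu inversion (4-nitrobenzoic acid, PPh3, DIAD, toluene) gives methyl (4S,4aR,5S,7R,8aS)-5-{[(tert-butyldimethylsilyl)oxy]methyl}-2,5,8a-trimethyl-4,7-bis[(4-nitrobenzoyl)oxy]-3,4,4a,5,6,7,8,8a-octahydronaphthalene-1-carboxylate F3.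
- K2CO3 in MeOH frees methyl (4S,4aR,5S,7R,8aS)-5-{[(tert-butyldimethylsilyl)oxy]methyl}-4,7-dihydroxy-2,5,8a-trimethyl-3,4,4a,5,6,7,8,8a-octahydronaphthalene-1-carboxylate F4.
- t-BuMe2SiOTf with 2,6-lutidine gives 15.

Step 3. Enantiofacial discrimination may be poor (the acetate can compete with the aldehyde for the boron centre), or the catalyst may be inhibited. The fallback sets out from 3 and comes back at 6; it makes the racemate and resolves it.
- Diels–Alder reaction of 3 with 4 promoted by EtAlCl2 (CH2Cl2, −78 °C) gives racemic cis-(6-formyl-2,6-dimethylcyclohex-2-en-1-yl)methyl acetate F5.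
- NaBH4, then K2CO3 in MeOH, gives racemic cis-(1,3-dimethylcyclohex-3-ene-1,2-diyl)dimethanol F6.
- Preparative chromatography on a chiral stationary phase (cellulose tris(3,5-dimethylphenylcarbamate)) separates the enantiomers; the (1S,2R)-enantiomer is 6.

**Further compounds**

F1 | step 9 | methyl (1S,4aR,5S,8aS)-5-{[(tert-butyldimethylsilyl)oxy]methyl}-2,5,8a-trimethyl-4,7-dioxo-1,4,4a,5,6,7,8,8a-octahydronaphthalene-1-carboxylate | CC1=CC(=O)[C@H]2[C@@](C)(CO[Si](C)(C)C(C)(C)C)CC(=O)C[C@]2(C)[C@H]1C(=O)OC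
F2 | step 9 | methyl (4R,4aR,5S,7S,8aS)-5-{[(tert-butyldimethylsilyl)oxy]methyl}-4,7-dihydroxy-2,5,8a-trimethyl-3,4,4a,5,6,7,8,8a-octahydronaphthalene-1-carboxylate | CC1=C(C(=O)OC)[C@@]2(C)C[C@H](O)C[C@](C)(CO[Si](C)(C)C(C)(C)C)[C@@H]2[C@H](O)C1
F3 | step 9 | methyl (4S,4aR,5S,7R,8aS)-5-{[(tert-butyldimethylsilyl)oxy]methyl}-2,5,8a-trimethyl-4,7-bis[(4-nitrobenzoyl)oxy]-3,4,4a,5,6,7,8,8a-octahydronaphthalene-1-carboxylate | CC1=C(C(=O)OC)[C@@]2(C)C[C@@H](OC(=O)c3ccc(cc3)[N+](=O)[O-])C[C@](C)(CO[Si](C)(C)C(C)(C)C)[C@@H]2[C@@H](OC(=O)c3ccc(cc3)[N+](=O)[O-])C1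
F4 | step 9 | methyl (4S,4aR,5S,7R,8aS)-5-{[(tert-butyldimethylsilyl)oxy]methyl}-4,7-dihydroxy-2,5,8a-trimethyl-3,4,4a,5,6,7,8,8a-octahydronaphthalene-1-carboxylate | CC1=C(C(=O)OC)[C@@]2(C)C[C@@H](O)C[C@](C)(CO[Si](C)(C)C(C)(C)C)[C@@H]2[C@@H](O)C1
F5 | step 3 | racemic cis-(6-formyl-2,6-dimethylcyclohex-2-en-1-yl)methyl acetate | CC1=CCCC(C)(C=O)C1COC(C)=O
F6 | step 3 | racemic cis-(1,3-dimethylcyclohex-3-ene-1,2-diyl)dimethanol | CC1=CCCC(C)(CO)C1CO
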